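## Retrosynthetic overview

Locants: C7 is the carbinol carbon on ring A (the catechol ring), C8 the carbon that carries the ring B aryloxy oxygen, C9 the hydroxymethyl carbon; ring B is the guaiacyl ring with the three-carbon chain.

1. Target 9 ⇐ 8: one hydride operation turns the C9 ester and the ring B side-chain ester into the two primary alcohols and strips both ring A acetates.
2. 8 ⇐ 2 + 4 + 5: C8 is taken back to the carbene carbon of ethyl diazoacetate, which forms C8–O with the ring B phenol and C7–C8 with the ring A aldehyde in one catalytic event.
3. The strategy rests on C8 being a CH bonded only to the ring B phenoxy oxygen, to C9 and to the C7 carbinol carbon, which is the pattern a carbene carbon shows after taking an O–H nucleophile and a carbonyl electrophile.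
4. No ring is formed; ring A comes from 3,4-dihydroxybenzaldehyde (acetylated so that the aldehyde is electron-poor) and ring B from dihydroferulic acid.
5. The ring B side chain is carried as the ethyl propanoate, so the carbene meets a single O–H and the final hydride step also delivers the 3-hydroxypropyl group without a separate deprotection.

Key step: step 3

Assumption: which enantiomer of the phosphoric acid gives the (2S,3S) ester cannot be derived from the related imine and glyoxylate trappings; the (R)-acid is written, and the (S)-acid is used with all else unchanged if the first run gives the (2R,3R) ester.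

## Route

Step 1
Reactants: 1 3-(4-hydroxy-3-methoxyphenyl)propanoic acid (dihydroferulic acid)
Product: 2 ethyl 3-(4-hydroxy-3-methoxyphenyl)propanoate (ring B phenol)
Conditions: EtOH, H2SO4 (cat.), reflux
Reagents that add atoms: ethanol, CCO
Why: Fischer esterification converts the aliphatic acid in excess ethanol under acid catalysis, while the phenol is not acylated under these conditions and no stereocentre is involved.

Step 2
Reactants: 3 3,4-dihydroxybenzaldehyde
Product: 4 3,4-diacetoxybenzaldehyde
Conditions: Ac2O (2.5 equiv), pyridine, CH2Cl2, 0 °C to rt, N2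
Reagents that add atoms: acetic anhydride, CC(=O)OC(C)=O
Why: O-acylation of both phenols by acetic anhydride with pyridine as acyl-transfer base leaves the formyl group alone and turns the electron-rich catechol aldehyde into an electron-poor acceptor.

Step 3
Reactants: 2 ethyl 3-(4-hydroxy-3-methoxyphenyl)propanoate; 4 3,4-diacetoxybenzaldehyde; 5 ethyl diazoacetate
Product: 8 ethyl (2S,3S)-3-(3,4-diacetoxyphenyl)-2-[4-(3-ethoxy-3-oxopropyl)-2-methoxyphenoxy]-3-hydroxypropanoate, via oxonium ylide 6 (not isolated), via E-enol 7 (not isolated)
Conditions: Rh2(OAc)4 (2 mol %), (R)-3,3′-bis(2,4,6-triisopropylphenyl)-1,1′-binaphthyl-2,2′-diyl hydrogen phosphate (10 mol %), 4 Å molecular sieves, CH2Cl2, 0 °C; 4 (2 equiv); 5 (1.5 equiv) added over 8 h by syringe pump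
Reagents that add atoms: none
Why: Proposed new method: Rh2(OAc)4 should take N2 out of 5 and hand the carbene carbon to the phenol oxygen of 2, the only O–H donor in the flask, giving oxonium ylide 6 (C8–O), whose proton moves to the ester oxygen to give E-enol 7; 7 is held at the P=O oxygen of the phosphoric acid while the P–OH proton activates the formyl group of 4, and the aldol-type addition inside this hydrogen-bonded assembly forms C7–C8 and gives 8 without closing any ring. The closest known reaction type is the three-component trapping of alcohol-derived oxonium ylides from aryl diazoacetates with aldehydes or imines under Rh2(OAc)4 and a chiral acid co-catalyst; the union of a phenol, an unsubstituted diazoacetate and a simple aryl aldehyde has no precedent. C8 and C7 (both S in 8) are set together in the C–C bond-forming event, the chiral pocket of the acid fixing which face of the enol meets which face of the aldehyde and so both the erythro relation and the absolute sense. The step needs trapping to beat the 1,2-proton shift that leads to the plain O–H insertion ester, and it needs erythro and facial selectivity. The two acetoxy groups of 4 make the formyl carbon electron-poor, 4 is in excess and 5 is fed slowly so that every ylide formed meets activated aldehyde, and the side chain of 2 offers no second O–H to the carbene.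

Step 4
Reactants: 8 ethyl (2S,3S)-3-(3,4-diacetoxyphenyl)-2-[4-(3-ethoxy-3-oxopropyl)-2-methoxyphenoxy]-3-hydroxypropanoate
Product: 9 (1S,2R)-1-(3,4-dihydroxyphenyl)-2-[4-(3-hydroxypropyl)-2-methoxyphenoxy]propane-1,3-diol
Conditions: LiAlH4 (5 equiv), THF, 0 °C to rt, Ar (8 added to the hydride); EtOAc quench, aq. potassium sodium tartrate, pH 5, EtOAc extraction
Reagents that add atoms: none
Why: Hydride reduction of carboxylic esters by LiAlH4 should convert the C9 ester and the side-chain ester into primary alcohols and cleave both aryl acetates in one operation, the cold inverse addition keeping reduction ahead of retro-aldol cleavage so that C7 and C8 pass through unchanged (the descriptor at C8 changes from S to R only because C9 drops in priority).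

## Compound list

1 | 3-(4-hydroxy-3-methoxyphenyl)propanoic acid (dihydroferulic acid) | COc1cc(CCC(=O)O)ccc1O | starting material
2 | ethyl 3-(4-hydroxy-3-methoxyphenyl)propanoate | CCOC(=O)CCc1ccc(O)c(OC)c1 | intermediate
3 | 3,4-dihydroxybenzaldehyde | O=Cc1ccc(O)c(O)c1 | starting material
4 | 3,4-diacetoxybenzaldehyde (4-formyl-1,2-phenylene diacetate) | CC(=O)Oc1ccc(C=O)cc1OC(C)=O | intermediate
5 | ethyl diazoacetate | CCOC(=O)C=[N+]=[N-] | starting material
6 | oxonium ylide, [4-(3-ethoxy-3-oxopropyl)-2-methoxyphenyl](2-ethoxy-2-oxoethan-1-id-1-yl)oxonium | CCOC(=O)[CH-][OH+]c1ccc(CCC(=O)OCC)cc1OC | intermediate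
7 | ethyl 3-{4-[(E)-2-ethoxy-2-hydroxyethenoxy]-3-methoxyphenyl}propanoate (E-enol, hydroxyl cis to the aryloxy group) | CCO/C(O)=C/Oc1ccc(CCC(=O)OCC)cc1OC | intermediate
8 | ethyl (2S,3S)-3-(3,4-diacetoxyphenyl)-2-[4-(3-ethoxy-3-oxopropyl)-2-methoxyphenoxy]-3-hydroxypropanoate (erythro) | CCOC(=O)CCc1ccc(O[C@H](C(=O)OCC)[C@@H](O)c2ccc(OC(C)=O)c(OC(C)=O)c2)c(OC)c1 | intermediate
9 | (1S,2R)-1-(3,4-dihydroxyphenyl)-2-[4-(3-hydroxypropyl)-2-methoxyphenoxy]propane-1,3-diol, (7S,8R), erythro | COc1cc(CCCO)ccc1O[C@H](CO)[C@@H](O)c1ccc(O)c(O)c1 | target

## Step count

Total steps: 4.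
Longest linear sequence: 3 steps (step 1 or step 2, then steps 3 and 4).

## Steps most likely to fail

**Step 3 (Proposed new method).** Proton transfer within the ylide or enol, possibly shuttled by the phosphoric acid itself, may outrun addition to the aldehyde, so that only carbene O–H insertion takes place. The addition may also proceed with poor erythro or facial control.

Fallback, from 2, rejoining the route at 9: the two bonds at C8 are made one after the other with an auxiliary, using known reaction types. Williamson etherification of 2 with (R)-4-benzyl-3-(chloroacetyl)oxazolidin-2-one (K2CO3, KI cat., MeCN) should give (4R)-4-benzyl-3-{2-[4-(3-ethoxy-3-oxopropyl)-2-methoxyphenoxy]acetyl}-1,3-oxazolidin-2-one F1. The MgCl2-catalysed direct anti-aldol reaction of N-acyloxazolidinones with aromatic aldehydes (MgCl2 cat., Et3N, Me3SiCl, EtOAc, rt) is then run with 4. Its soft enolisation touches only the imide and leaves the acetates and the side-chain ester alone. Attack on the chelated magnesium enolate opposite the benzyl group is expected to give (4R)-4-benzyl-3-[(2S,3S)-3-(3,4-diacetoxyphenyl)-2-[4-(3-ethoxy-3-oxopropyl)-2-methoxyphenoxy]-3-(trimethylsilyloxy)propanoyl]-1,3-oxazolidin-2-one F2. The α-aryloxy case is an extension of the documented substrate range, and the facial sense is reasoned by analogy with auxiliary alkylations. LiBH4 in THF/MeOH then cleaves the auxiliary reductively and reduces the side-chain ester and the aryl acetates. Dilute acid in the work-up removes the silyl ether and gives 9, so step 4 is not needed.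

**Step 4.** Retro-aldol cleavage or epimerisation through the C7 alkoxide may set in before the C9 ester is reduced. The polar, air-sensitive catechol may also be lost in the aluminium work-up.

Fallback, from 8, rejoining at 9: the C7 hydroxyl is capped first. Et3SiOTf and 2,6-lutidine in CH2Cl2 at −78 °C should give ethyl (2S,3S)-3-(3,4-diacetoxyphenyl)-2-[4-(3-ethoxy-3-oxopropyl)-2-methoxyphenoxy]-3-(triethylsilyloxy)propanoate F3, which has no alkoxide that could fragment. LiAlH4 in THF then reduces both esters and cleaves the acetates to give 4-[(1S,2R)-3-hydroxy-2-[4-(3-hydroxypropyl)-2-methoxyphenoxy]-1-(triethylsilyloxy)propyl]benzene-1,2-diol F4, which is less polar and easier to extract and purify. Et3N·3HF in MeCN at rt removes the silyl group under near-neutral conditions and gives 9.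

**Step 2.** The formyl group may be over-acylated to the geminal diacetate, or the catecholate may be oxidised by air under the basic conditions, giving mixtures.

Fallback, from 3, rejoining at 4: acylation is driven to completion under acid, with no phenoxide present. Ac2O with catalytic H2SO4 at 0 °C should give 4-(diacetoxymethyl)-1,2-phenylene diacetate F5, in which the formyl group is deliberately carried as the acylal. Brief treatment with dilute aqueous H2SO4 in THF at rt then hydrolyses the geminal diacetate, which reacts much faster than the aryl acetates, and gives 4.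

## Further compounds

F1 | step 3 | (4R)-4-benzyl-3-{2-[4-(3-ethoxy-3-oxopropyl)-2-methoxyphenoxy]acetyl}-1,3-oxazolidin-2-one | CCOC(=O)CCc1ccc(OCC(=O)N2[C@H](Cc3ccccc3)COC2=O)c(OC)c1
F2 | step 3 | (4R)-4-benzyl-3-[(2S,3S)-3-(3,4-diacetoxyphenyl)-2-[4-(3-ethoxy-3-oxopropyl)-2-methoxyphenoxy]-3-(trimethylsilyloxy)propanoyl]-1,3-oxazolidin-2-one | CCOC(=O)CCc1ccc(O[C@H](C(=O)N2[C@H](Cc3ccccc3)COC2=O)[C@@H](O[Si](C)(C)C)c4ccc(OC(C)=O)c(OC(C)=O)c4)c(OC)c1
F3 | step 4 | ethyl (2S,3S)-3-(3,4-diacetoxyphenyl)-2-[4-(3-ethoxy-3-oxopropyl)-2-methoxyphenoxy]-3-(triethylsilyloxy)propanoate | CCOC(=O)CCc1ccc(O[C@H](C(=O)OCC)[C@@H](O[Si](CC)(CC)CC)c2ccc(OC(C)=O)c(OC(C)=O)c2)c(OC)c1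
F4 | step 4 | 4-[(1S,2R)-3-hydroxy-2-[4-(3-hydroxypropyl)-2-methoxyphenoxy]-1-(triethylsilyloxy)propyl]benzene-1,2-diol | COc1cc(CCCO)ccc1O[C@H](CO)[C@@H](O[Si](CC)(CC)CC)c1ccc(O)c(O)c1
F5 | step 2 | 4-(diacetoxymethyl)-1,2-phenylene diacetate | CC(=O)OC(OC(C)=O)c1ccc(OC(C)=O)c(OC(C)=O)c1
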